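**Plan**

1. Retrosynthesis: the C11–OOH group and the C6=C7 bond go back to a 7(11)-en-8-one (Schenck ene). The ester C–O, both C–O bonds at C3/C4 (cis-dihydroxylation of a Δ3 alkene) and the C5–H bond (hydrogenation of a Δ5 alkene) are then removed. The C5–C6 bond of ring B is cut next, then C7–C8, C10–C9 and C10–CH3.
2. Forward: ring A is (R)-carvone. Its C6 becomes the quaternary C10 by two enolate alkylations, the isopropenyl group is excised, a 2-acylallyl carbonate arm is attached at C8, and ring B is closed last by joining C6 to the ring A carbonyl carbon C5.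
3. Enabling feature: ring B contains the 2-acylallyl triad C6–C7(–C8=O)–C11. A phosphine adds at C6 with loss of the C11 carbonate, the ylide at C6 olefinates the C5 ketone of ring A, and singlet oxygen later transposes the same triad back (O on C11, C6=C7).
4. Stereochemistry: C10 comes from the carvone stereocentre (second alkylation anti to isopropenyl). C3 and C4 come from α-face osmylation of the Δ3 bond, anti to the C10 methyl. C5 comes from hydroxyl-directed α-face hydrogenation of the Δ5 bond. The Z ester geometry comes from angelic acid.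

Key step: step 6

Remark: bicyclic compounds are named with eudesmane numbering (ring A = C1–C5 and C10, ring B = C5–C10, C11–C13 on C7, C14 on C10, C15 on C4; α = the face opposite the C10 methyl). Compound 7 is used as its mixture of C6 epimers, since that centre is re-enolised in step 3.

**Route**

Step 1
Reactants: 1 bromoethene (vinyl bromide); 2 acetone
Product: 4 3-bromo-2-methylbut-3-en-2-ol, via 1-bromo-1-lithioethene 3 (not isolated)
Conditions: LiN(i-Pr)2, THF/Et2O/pentane, −110 °C; acetone, −110 → −78 °C; H2O
Reagents that add atoms: none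
Why: Deprotonation of bromoethene at the bromine-bearing carbon gives a vinylic carbenoid that is stable at very low temperature and adds to the ketone (organolithium 1,2-addition), giving the achiral 2-bromoallylic tertiary alcohol.

Step 2
Reactants: 5 (R)-(−)-carvone
Product: 7 6-methylcarvone [(5R,6S)-2,6-dimethyl-5-(prop-1-en-2-yl)cyclohex-2-en-1-one drawn; C6 epimers carried together], via lithium enolate 6 (not isolated)
Conditions: LiN(i-Pr)2, THF, −78 °C; MeI, −78 → 0 °C
Reagents that add atoms: iodomethane, CI
Why: Kinetic deprotonation of the enone at the α′ carbon C6 followed by SN2 methylation (enolate alkylation) installs the future C14 methyl, the new C6 centre being irrelevant because it is re-enolised in step 3.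

Step 3
Reactants: 7 6-methylcarvone; 8 2-bromo-N-methoxy-N-methylacetamide
Product: 10 2-[(1S,6S)-1,3-dimethyl-2-oxo-6-(prop-1-en-2-yl)cyclohex-3-en-1-yl]-N-methoxy-N-methylacetamide, via lithium enolate 9 (not isolated)
Conditions: LiN(i-Pr)2, THF/DMPU, −78 °C; 8, −78 → −20 °C
Reagents that add atoms: none
Why: The tetrasubstituted α′ enolate is alkylated by the α-bromo amide (enolate alkylation) on the face opposite the neighbouring isopropenyl group, so the acetamide arm ends trans and the methyl cis to isopropenyl, which sets the quaternary centre that becomes C10 (R in the target).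

Step 4
Reactants: 10
Product: 12 2-[(1R)-1,3-dimethyl-2-oxocyclohex-3-en-1-yl]-N-methoxy-N-methylacetamide, via methoxy hydroperoxide 11 (not isolated)
Conditions: O3, MeOH, −78 °C; FeSO4·7H2O, PhSH, 0 °C → rt
Reagents that add atoms: none
Why: Ozone cleaves the electron-rich isopropenyl alkene in preference to the conjugated ring alkene, and single-electron reduction of the resulting α-methoxy hydroperoxide by FeSO4 triggers β-scission of the alkoxyl radical (loss of methyl acetate) and hydrogen-atom capture from the thiol (dealkenylative hydrogenation), which removes the relay stereocentre and leaves the quaternary centre untouched.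

Step 5
Reactants: 12; 4
Product: 15 tert-butyl 5-[(1R)-1,3-dimethyl-2-oxocyclohex-3-en-1-yl]-2-methyl-3-methylidene-4-oxopentan-2-yl carbonate, via 2-lithioallyl lithium alkoxide 13 (not isolated), via tetrahedral dilithium adduct 14 (not isolated)
Conditions: 4, t-BuLi (3 equiv), Et2O, −78 °C; 12, THF, −78 °C; Boc2O, −78 → 0 °C; H2O
Reagents that add atoms: di-tert-butyl dicarbonate, CC(C)(C)OC(=O)OC(=O)OC(C)(C)C
Why: Bromine–lithium exchange gives a 2-lithioallyl alkoxide that adds once to the N-methoxy-N-methylamide (chelated tetrahedral adduct, ketone synthesis) faster than to the ring ketone shielded by the adjacent quaternary carbon, and the tertiary lithium alkoxide is acylated in the same flask by Boc2O to give the Morita–Baylis–Hillman-type carbonate without any new stereocentre.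

Step 6
Reactants: 15
Product: 17 (10R)-eudesma-3,5,7(11)-trien-8-one, via allylic phosphonium ylide 16 (not isolated)
Conditions: PBu3 (1.2 equiv), toluene (0.01 M), rt → 90 °C
Reagents that add atoms: none
Why: Proposed new method: tributylphosphine adds to the terminal methylene C6 of the 2-acylallyl carbonate in an SN2′ addition–elimination that expels tert-butyl carbonate from C11, the tert-butoxide released on loss of CO2 deprotonates the allylic phosphonium salt, and ylide 16 undergoes an intramolecular Wittig reaction with the ring A ketone C5 to give the C5=C6 bond and tributylphosphine oxide. The closest known reaction type is the phosphine-mediated olefination of aldehydes with Morita–Baylis–Hillman carbonates (allylic ylide formation, then Wittig), here run intramolecularly on a ketone. Ring B is closed by 6-exo-trig addition of the ylide carbon C6 to the C5 carbonyl, followed by oxaphosphetane collapse. No stereocentre is created because C5 becomes sp2, C10 is untouched, and the C5 configuration is deferred to step 8. The step needs attack through C6 rather than C11 of the ambident ylide and 1,2- rather than conjugate attack on the ring A enone: attack through C11 would give only a congested, reversible alkoxide whereas attack through the phosphorus-bearing C6 is drained irreversibly to the alkene, and the four-atom tether cannot reach the enone β-carbon C3. A trialkylphosphine is chosen because its ylide is more nucleophilic toward the hindered, conjugated ketone, and high dilution suppresses intermolecular ylide–enone reactions.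

Step 7
Reactants: 17
Product: 18 (3R,4S,10R)-3,4-dihydroxyeudesma-5,7(11)-dien-8-one
Conditions: OsO4 (cat.), NMO, acetone/H2O, 0 °C
Reagents that add atoms: osmium tetroxide, O=[Os](=O)(=O)=O; N-methylmorpholine N-oxide, C[N+]1([O-])CCOCC1; water, O
Why: Catalytic cis-dihydroxylation should select the Δ3 bond, the most electron-rich and least hindered alkene at the end of the triene remote from the carbonyl, and add from the α face anti to the pseudoaxial C10 methyl, setting C3 (R) and C4 (S) together.

Step 8
Reactants: 18
Product: 19 (3R,4S,5R,10R)-3,4-dihydroxyeudesm-7(11)-en-8-one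
Conditions: [Ir(cod)(PCy3)(py)]PF6 (cat.), H2 (1 atm), CH2Cl2, 0 °C → rt
Reagents that add atoms: none
Why: The cationic iridium catalyst binds the allylic 4α-hydroxyl and delivers H2 to the α face of the trisubstituted C5=C6 bond (hydroxyl-directed homogeneous hydrogenation), placing H5 α and trans to the C10 methyl, which also shields the β face, while the remote tetrasubstituted enone alkene is left alone.

Step 9
Reactants: 19; 20 angelic acid [(Z)-2-methylbut-2-enoic acid]
Product: 22 (3R,4S,5R,10R)-3-[(Z)-2-methylbut-2-enoyloxy]-4-hydroxyeudesm-7(11)-en-8-one, via mixed anhydride 21 (not isolated)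
Conditions: 20, 2,4,6-Cl3C6H2COCl, Et3N, toluene, rt; 19, 80 °C
Reagents that add atoms: none
Why: The mixed anhydride with the hindered aroyl chloride transfers only its angeloyl group to the secondary 3α-hydroxyl (Yamaguchi-type esterification run without a nucleophilic catalyst), leaving the tertiary 4α-hydroxyl free and the Z double bond unisomerised.

Step 10
Reactants: 22
Product: 23 (3R,4S,5R,10R)-3-[(Z)-2-methylbut-2-enoyloxy]-4-hydroxy-11-hydroperoxyeudesm-6-en-8-one (target)
Conditions: O2, hν (visible), tetraphenylporphyrin (cat.), CH2Cl2, 0 °C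
Reagents that add atoms: dioxygen, O=O
Why: Singlet oxygen reacts with the s-cis tetrasubstituted enone in a Schenck ene reaction that removes a C6 hydrogen from the ring position geminal to the carbonyl and bonds oxygen to C11, giving the tertiary hydroperoxide and the C6=C7 enone without a new stereocentre, while the electron-poor angelate alkene is much less reactive.

**Compound list**

1 | bromoethene (vinyl bromide) | C=CBr | starting material
2 | acetone | CC(C)=O | starting material
3 | 1-bromo-1-lithioethene | [Li]C(Br)=C | intermediate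
4 | 3-bromo-2-methylbut-3-en-2-ol | CC(C)(O)C(Br)=C | intermediate
5 | (R)-(−)-carvone, (5R)-2-methyl-5-(prop-1-en-2-yl)cyclohex-2-en-1-one | CC(=C)[C@@H]1CC=C(C)C(=O)C1 | starting material
6 | lithium enolate of 5 (O–Li on C1, C1=C6) | CC(=C)[C@@H]1CC=C(C)C(O[Li])=C1 | intermediate
7 | 6-methylcarvone, (5R,6S)-2,6-dimethyl-5-(prop-1-en-2-yl)cyclohex-2-en-1-one (trans epimer drawn; 6R epimer also present) | O=C1C(C)=CC[C@@H](C(C)=C)[C@@H]1C | intermediate
8 | 2-bromo-N-methoxy-N-methylacetamide | CON(C)C(=O)CBr | starting material
9 | lithium enolate of 7 (O–Li on C1, C1=C6) | CC(=C)[C@@H]1CC=C(C)C(O[Li])=C1C | intermediate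
10 | 2-[(1S,6S)-1,3-dimethyl-2-oxo-6-(prop-1-en-2-yl)cyclohex-3-en-1-yl]-N-methoxy-N-methylacetamide (acetamide arm trans, methyl cis to isopropenyl) | O=C1C(C)=CC[C@@H](C(C)=C)[C@]1(C)CC(=O)N(C)OC | intermediate
11 | α-methoxy hydroperoxide of 10 (isopropenyl carbon converted to C(CH3)(OCH3)OOH, ring centres unchanged, peroxyacetal carbon unassigned) | O=C1C(C)=CC[C@@H](C(C)(OC)OO)[C@]1(C)CC(=O)N(C)OC | intermediate
12 | 2-[(1R)-1,3-dimethyl-2-oxocyclohex-3-en-1-yl]-N-methoxy-N-methylacetamide | O=C1C(C)=CCC[C@]1(C)CC(=O)N(C)OC | intermediate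
13 | lithium 3-lithio-2-methylbut-3-en-2-olate | [Li]OC(C)(C)C([Li])=C | intermediate
14 | dilithium tetrahedral adduct of 12 with 13 (lithium hemiaminal alkoxide, carbinol carbon unassigned) | O=C1C(C)=CCC[C@]1(C)CC(O[Li])(N(C)OC)C(=C)C(C)(C)O[Li] | intermediate
15 | tert-butyl 5-[(1R)-1,3-dimethyl-2-oxocyclohex-3-en-1-yl]-2-methyl-3-methylidene-4-oxopentan-2-yl carbonate | O=C1C(C)=CCC[C@]1(C)CC(=O)C(=C)C(C)(C)OC(=O)OC(C)(C)C | intermediate
16 | tributyl{2-[2-((1R)-1,3-dimethyl-2-oxocyclohex-3-en-1-yl)acetyl]-3-methylbut-2-en-1-ylidene}phosphorane | O=C1C(C)=CCC[C@]1(C)CC(=O)C(C=P(CCCC)(CCCC)CCCC)=C(C)C | intermediate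
17 | (10R)-eudesma-3,5,7(11)-trien-8-one | CC1=CCC[C@]2(C)CC(=O)C(=C(C)C)C=C12 | intermediate
18 | (3R,4S,10R)-3,4-dihydroxyeudesma-5,7(11)-dien-8-one (3α,4α-diol) | O[C@@H]1CC[C@]2(C)CC(=O)C(=C(C)C)C=C2[C@]1(C)O | intermediate
19 | (3R,4S,5R,10R)-3,4-dihydroxyeudesm-7(11)-en-8-one (3α,4α-diol, 5α-H) | O[C@@H]1CC[C@]2(C)CC(=O)C(=C(C)C)C[C@H]2[C@]1(C)O | intermediate
20 | angelic acid, (Z)-2-methylbut-2-enoic acid | C/C=C(/C)C(=O)O | starting material
21 | (Z)-2-methylbut-2-enoic 2,4,6-trichlorobenzoic anhydride | C/C=C(/C)C(=O)OC(=O)c1c(Cl)cc(Cl)cc1Cl | intermediate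
22 | (3R,4S,5R,10R)-3-[(Z)-2-methylbut-2-enoyloxy]-4-hydroxyeudesm-7(11)-en-8-one | C/C=C(/C)C(=O)O[C@@H]1CC[C@]2(C)CC(=O)C(=C(C)C)C[C@H]2[C@]1(C)O | intermediate
23 | (3R,4S,5R,10R)-3-[(Z)-2-methylbut-2-enoyloxy]-4-hydroxy-11-hydroperoxyeudesm-6-en-8-one | C/C=C(/C)C(=O)O[C@@H]1CC[C@]2(C)CC(=O)C(C(C)(C)OO)=C[C@H]2[C@]1(C)O | target

**Step count and risks**

Total step count: 10. Longest linear sequence: 9 steps (steps 2–10, from 5 to 23); step 1 is a one-step side branch.

Steps most likely to fail:

1. Step 6 (Proposed new method). The carbonyl olefination of the hindered, conjugated C5 ketone by the allylic ylide may be slow, so that intermolecular ylide–enone annulation, ylide protonation or base-induced isomerisation takes over. Fallback, from 15 back to 17: heating 15 with triethyl phosphite effects an SN2′ Michaelis–Arbuzov substitution and gives the isolable diethyl {2-[2-((1R)-1,3-dimethyl-2-oxocyclohex-3-en-1-yl)acetyl]-3-methylbut-2-en-1-yl}phosphonate F1. Treatment of F1 with NaH in THF at high dilution then closes ring B by an intramolecular Horner–Wadsworth–Emmons olefination of the C5 ketone and returns to 17.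

2. Step 5. The alkenyllithium may add to the ring ketone or act as a base toward the amide α-CH2, and the hindered tertiary alkoxide may be carbonated incompletely. Fallback, from 7 and 4 back to 15, under neutral acyl cross-coupling conditions: enolate 9 is alkylated with tert-butyl bromoacetate to give tert-butyl 2-[(1S,6S)-1,3-dimethyl-2-oxo-6-(prop-1-en-2-yl)cyclohex-3-en-1-yl]acetate F2. Dealkenylative hydrogenation as in step 4 gives tert-butyl 2-[(1R)-1,3-dimethyl-2-oxocyclohex-3-en-1-yl]acetate F3. CF3CO2H cleaves the ester to 2-[(1R)-1,3-dimethyl-2-oxocyclohex-3-en-1-yl]acetic acid F4, and oxalyl chloride converts it to 2-[(1R)-1,3-dimethyl-2-oxocyclohex-3-en-1-yl]acetyl chloride F5. Separately, 4 is lithiated as in step 5 and treated with Bu3SnCl and then Boc2O to give tert-butyl 2-methyl-3-(tributylstannyl)but-3-en-2-yl carbonate F6. Stille–Migita acylation of F5 with F6 (Pd2(dba)3, AsPh3, THF) gives 15 without exposing the ring ketone to an organolithium.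

3. Step 8. The cross-conjugated dienone may be over-reduced or isomerised, or the C5=C6 bond may turn over slowly. Fallback, from 18 back to 19, metal-free: diimide generated in situ from 2-nitrobenzenesulfonohydrazide and Et3N in CH2Cl2 transfers H2 in a concerted syn manner to the α face of the trisubstituted C5=C6 bond, the β face being blocked by the C10 and C4 methyls, and does not reduce the tetrasubstituted C7=C11 bond. No new compound arises on the way (F0).

**Further compounds**

F1 | step 6 | diethyl {2-[2-((1R)-1,3-dimethyl-2-oxocyclohex-3-en-1-yl)acetyl]-3-methylbut-2-en-1-yl}phosphonate | O=C1C(C)=CCC[C@]1(C)CC(=O)C(CP(=O)(OCC)OCC)=C(C)C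
F2 | step 5 | tert-butyl 2-[(1S,6S)-1,3-dimethyl-2-oxo-6-(prop-1-en-2-yl)cyclohex-3-en-1-yl]acetate | O=C1C(C)=CC[C@@H](C(C)=C)[C@]1(C)CC(=O)OC(C)(C)C
F3 | step 5 | tert-butyl 2-[(1R)-1,3-dimethyl-2-oxocyclohex-3-en-1-yl]acetate | O=C1C(C)=CCC[C@]1(C)CC(=O)OC(C)(C)C
F4 | step 5 | 2-[(1R)-1,3-dimethyl-2-oxocyclohex-3-en-1-yl]acetic acid | O=C1C(C)=CCC[C@]1(C)CC(=O)O
F5 | step 5 | 2-[(1R)-1,3-dimethyl-2-oxocyclohex-3-en-1-yl]acetyl chloride | O=C1C(C)=CCC[C@]1(C)CC(=O)Cl
F6 | step 5 | tert-butyl 2-methyl-3-(tributylstannyl)but-3-en-2-yl carbonate | CCCC[Sn](CCCC)(CCCC)C(=C)C(C)(C)OC(=O)OC(C)(C)C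
F0 | step 8 | none | none
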